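**Plan**

- Retrosynthetic cuts, in order: O-acetyl; quinone (from an 11,12,14-trimethoxy arene); C3–C4 and C4–C18 (two alkylations of a δ-lactone enolate); the lactone at C19 (lactol from a C19 acetal and the C20 alcohol); C5–C10; then C10–C1, C7–C6 and C9–C10 around ring C.
- Enabling feature: ring B is a 1,2-dihydronaphthalene in which C10 carries one oxygenated carbon (C20) and C6=C7 lies γ,δ to it, so C20–C10–C5–C6=C7 is the retron of an ester-enolate Claisen shift. Because C7 and C10 sit on the adjacent ring C carbons C8 and C9, the allyl ester is a six-membered lactone (a 1-alkenylisochroman-3-one), and the shift contracts this oxacycle to carbocyclic ring B while the ring oxygen moves out onto C20.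
- Forward ring order: ring C (bought) → temporary isochromanone ring → ring B (key step) → δ-lactone → ring A → quinone.
- Helpers: C20 passes through the CO2R level and is reduced; C19 travels as a diethyl acetal; C1–C3 travel as a 3-chloropropyl group.
- Stereochemistry: C7 is set by ligand-controlled alkenylzinc addition and relayed to C10 and C5 through the boat transition state of the Claisen step (E-alkene, hence H5 anti to C20), C7 itself becoming sp2; C4 follows from the bridged ring closure.

Key step: step 9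

Remark: positions are named by abietane numbering (C18 = methyl on C4, C19 = lactone carbonyl, C20 = OCH2 on C10, ring C = C8, C9, C11–C14). Compound 11, 1-chloro-3-iodopropane, (c-C6H11)2BH and (−)-MIB, which is (2S)-(−)-3-exo-(morpholino)isoborneol, are taken as purchasable.

Step 1
Reactants: 1 1,2,4-trimethoxybenzene
Product: 3 2-(2,3,6-trimethoxyphenyl)propan-2-ol, via aryllithium 2 (not isolated)
Conditions: n-BuLi, THF, 0 → 25 °C; acetone, −78 → 25 °C; H2O
Reagents that add atoms: acetone CC(C)=O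
Why: Directed ortho-metalation removes the proton flanked by two methoxy groups, and the aryllithium adds to acetone (1,2-addition).

Step 2
Reactants: 3 2-(2,3,6-trimethoxyphenyl)propan-2-ol
Product: 4 2-isopropyl-1,3,4-trimethoxybenzene
Conditions: Et3SiH, CF3CO2H, CH2Cl2, 0 °C
Reagents that add atoms: none
Why: Ionic hydrogenation, in which the tertiary benzylic cation stabilised by two ortho methoxy groups is reduced by hydride transfer from the silane.

Step 3
Reactants: 4 2-isopropyl-1,3,4-trimethoxybenzene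
Product: 5 3-isopropyl-2,4,5-trimethoxybenzaldehyde
Conditions: Cl2CHOMe, TiCl4, CH2Cl2, −10 → 0 °C; H2O
Reagents that add atoms: dichloromethyl methyl ether COC(Cl)Cl; water O
Why: Rieche formylation should attack the ring position (C8) that is ortho to one methoxy group and para to another, the other free position (C9) being activated by a single ortho methoxy group only.

Step 4
Reactants: 5 3-isopropyl-2,4,5-trimethoxybenzaldehyde
Product: 10 6-[2-(tert-butyldimethylsilyloxy)ethyl]-3-isopropyl-2,4,5-trimethoxybenzaldehyde, via amino alkoxide 6 (not isolated), via aryllithium 7 (not isolated), via lithium alkoxide 8 (not isolated), via silyl ether 9 (not isolated)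
Conditions: Me2NCH2CH2N(Me)Li (from Me2NCH2CH2NHMe, n-BuLi), THF, −20 °C; n-BuLi, −20 °C; ethylene oxide, −78 → 0 °C; t-BuMe2SiCl, 0 → 25 °C; H2O
Reagents that add atoms: ethylene oxide C1CO1; tert-butyldimethylsilyl chloride CC(C)(C)[Si](C)(C)Cl
Why: Directed ortho-metalation, in which the aldehyde is masked in the flask as its α-amino alkoxide and, together with the C11 methoxy group, directs lithiation to the only ring C–H (C9); epoxide opening and O-silylation follow, and hydrolysis returns the aldehyde.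

Step 5
Reactants: 10 6-[2-(tert-butyldimethylsilyloxy)ethyl]-3-isopropyl-2,4,5-trimethoxybenzaldehyde; 11 4,4-diethoxybut-1-yne
Product: 14 (1S,2E)-1-{6-[2-(tert-butyldimethylsilyloxy)ethyl]-3-isopropyl-2,4,5-trimethoxyphenyl}-5,5-diethoxypent-2-en-1-ol, via alkenylborane 12 (not isolated), via alkenylzinc 13 (not isolated)
Conditions: 11, (c-C6H11)2BH, toluene, 0 → 25 °C; Et2Zn, −78 °C; (−)-MIB (5 mol %), 10, −20 → 0 °C; H2O
Reagents that add atoms: none
Why: Catalytic asymmetric alkenylzinc addition, in which syn-hydroboration fixes the E alkene, boron-to-zinc exchange gives the alkenylzinc, and the (−)-MIB zinc alkoxide is expected to deliver the alkenyl group to the Si face of the aldehyde as it does with benzaldehyde, giving the (S) carbinol at C7.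

Step 6
Reactants: 14 (1S,2E)-1-{6-[2-(tert-butyldimethylsilyloxy)ethyl]-3-isopropyl-2,4,5-trimethoxyphenyl}-5,5-diethoxypent-2-en-1-ol
Product: 15 (1S,2E)-5,5-diethoxy-1-[6-(2-hydroxyethyl)-3-isopropyl-2,4,5-trimethoxyphenyl]pent-2-en-1-ol
Conditions: Bu4NF, THF, 0 °C
Reagents that add atoms: none
Why: Fluoride-induced desilylation frees the primary alcohol while the acetal and the allylic carbinol are inert.

Step 7
Reactants: 15 (1S,2E)-5,5-diethoxy-1-[6-(2-hydroxyethyl)-3-isopropyl-2,4,5-trimethoxyphenyl]pent-2-en-1-ol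
Product: 17 (1S)-1-[(1E)-4,4-diethoxybut-1-en-1-yl]-7-isopropyl-5,6,8-trimethoxyisochroman-3-one, via lactol 16 (not isolated)
Conditions: TEMPO (20 mol %), PhI(OAc)2, CH2Cl2, 25 °C
Reagents that add atoms: none
Why: Oxoammonium-mediated oxidative lactonisation of a 1,5-diol, in which the unhindered primary alcohol is oxidised first, the aldehyde is trapped by the C7 hydroxyl as a six-membered lactol, and this is oxidised on to the lactone with C7 untouched.

Step 8
Reactants: 17 (1S)-1-[(1E)-4,4-diethoxybut-1-en-1-yl]-7-isopropyl-5,6,8-trimethoxyisochroman-3-one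
Product: 19 (1S)-4-(3-chloropropyl)-1-[(1E)-4,4-diethoxybut-1-en-1-yl]-7-isopropyl-5,6,8-trimethoxyisochroman-3-one, via lithium enolate 18 (not isolated)
Conditions: LiN(iPr)2, THF, −78 °C; ICH2CH2CH2Cl, DMPU, −78 → −40 °C
Reagents that add atoms: 1-chloro-3-iodopropane ClCCCI
Why: Enolate alkylation at the benzylic lactone α-carbon (C10) with the iodide end of the dihalide; the new centre at C10 is formed without control, which does not matter because it is planarised in step 9.

Step 9
Reactants: 19 (1S)-4-(3-chloropropyl)-1-[(1E)-4,4-diethoxybut-1-en-1-yl]-7-isopropyl-5,6,8-trimethoxyisochroman-3-one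
Product: 23 methyl (1R,2R)-1-(3-chloropropyl)-2-(2,2-diethoxyethyl)-6-isopropyl-5,7,8-trimethoxy-1,2-dihydronaphthalene-1-carboxylate, via silyl ketene acetal 20 (not isolated), via silyl ester 21 (not isolated), via carboxylic acid 22 (not isolated)
Conditions: LiN(iPr)2, Me3SiCl, Et3N, THF, −78 °C; toluene, 25 → 80 °C; MeOH; Me3SiCHN2, toluene/MeOH, 0 °C
Reagents that add atoms: (trimethylsilyl)diazomethane C[Si](C)(C)C=[N+]=[N-]
Why: Deprotonation at C10 (the only readily enolisable position) and O-silylation give the cyclic silyl ketene acetal, in which O–C20=C10 and the allyl unit C7–C6=C5 form an allyl vinyl ether held in one six-membered ring, and a concerted suprafacial [3,3]-sigmatropic shift (Ireland–Claisen rearrangement) forms C5–C10 as C7–O breaks. The closest known reaction types are the Ireland–Claisen ring contraction of ω-alkenyl lactone silyl ketene acetals to cycloalkenecarboxylic acids and the thermal Claisen rearrangement of 2-alkenyl-3,4-dihydro-2H-pyrans to cyclohex-3-enecarbaldehydes, here with the oxacycle benzo-fused. Ring B is closed through a boat-shaped six-centre transition state with the arene bond C8–C9 as a third bridge, the only topology the ring allows, which converts the six-membered oxacycle into the six-membered carbocycle and leaves C6=C7 cis inside ring B. C10 is set because C5 can only reach the face of the ketene acetal on which the alkenyl group sits, which is fixed by the (S) centre at C7, and C5 is set by the E geometry of C5=C6, which puts the C4 chain outside and H5 anti to C20, giving (5R,10R) in abietane numbering. The step needs the concerted shift to outrun ionisation of the benzylic, allylic C7–O bond (which would erase the chirality transfer) and needs O- rather than C-silylation; a base-buffered medium free of strong Lewis acid and the relief of peri strain at C10 on pyramidalisation should favour the concerted path.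

Step 10
Reactants: 23 methyl (1R,2R)-1-(3-chloropropyl)-2-(2,2-diethoxyethyl)-6-isopropyl-5,7,8-trimethoxy-1,2-dihydronaphthalene-1-carboxylate
Product: 25 (4aR,10bR)-10b-(3-chloropropyl)-8-isopropyl-7,9,10-trimethoxy-3,4,4a,10b-tetrahydro-1H-benzo[h]isochromen-3-ol, via hydroxy acetal 24 (not isolated)
Conditions: iBu2AlH, CH2Cl2, −78 → 0 °C; AcOH/THF/H2O, 40 °C
Reagents that add atoms: water O
Why: Ester reduction to the neopentyl C20 alcohol (chloride and alkene untouched) followed by acetal hydrolysis, after which the C19 aldehyde is captured by the C20 hydroxyl as a six-membered lactol (C4 and C20 are cis on ring B); the anomeric centre does not matter.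

Step 11
Reactants: 25 (4aR,10bR)-10b-(3-chloropropyl)-8-isopropyl-7,9,10-trimethoxy-3,4,4a,10b-tetrahydro-1H-benzo[h]isochromen-3-ol
Product: 26 (4aR,10bR)-10b-(3-chloropropyl)-8-isopropyl-7,9,10-trimethoxy-1,4,4a,10b-tetrahydro-3H-benzo[h]isochromen-3-one
Conditions: TEMPO (20 mol %), PhI(OAc)2, CH2Cl2, 25 °C
Reagents that add atoms: none
Why: Oxoammonium oxidation of the lactol gives the δ-lactone with the carbonyl at C19 and the oxygen on C20.

Step 12
Reactants: 26 (4aR,10bR)-10b-(3-chloropropyl)-8-isopropyl-7,9,10-trimethoxy-1,4,4a,10b-tetrahydro-3H-benzo[h]isochromen-3-one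
Product: 28 (4aS,10bR)-10b-(3-chloropropyl)-8-isopropyl-7,9,10-trimethoxy-4-methyl-1,4,4a,10b-tetrahydro-3H-benzo[h]isochromen-3-one, via lithium enolate 27 (not isolated)
Conditions: LiN(iPr)2, THF, −78 °C; MeI, −78 °C
Reagents that add atoms: iodomethane CI
Why: Lactone enolate alkylation introduces C18 at a temperature at which the chloride should not react; the configuration at C4 does not matter because it is planarised in step 13.

Step 13
Reactants: 28 (4aS,10bR)-10b-(3-chloropropyl)-8-isopropyl-7,9,10-trimethoxy-4-methyl-1,4,4a,10b-tetrahydro-3H-benzo[h]isochromen-3-one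
Product: 29 (4S,5R,10R)-11,12,14-trimethoxyabieta-6,8,11,13-tetraen-19,20-olide
Conditions: KN(SiMe3)2, THF/DMPU, −78 → 25 °C
Reagents that add atoms: none
Why: Intramolecular enolate C-alkylation (6-exo-tet) closes ring A; the C3 chloride can reach the C4 enolate only from the face on which the C10 chain lies, so the bridged lactone forms with C19 and C20 necessarily cis (4S) and the methyl group exo.

Step 14
Reactants: 29 (4S,5R,10R)-11,12,14-trimethoxyabieta-6,8,11,13-tetraen-19,20-olide
Product: 30 (4S,5R,10R)-12-methoxy-11,14-dioxoabieta-6,8,12-trien-19,20-olide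
Conditions: (NH4)2Ce(NO3)6, MeCN/H2O, 0 °C
Reagents that add atoms: water O
Why: Oxidative demethylation of the para-related C11 and C14 methoxy groups should give the 2-methoxy-1,4-benzoquinone, the usual outcome for 1,2,4-trimethoxyarenes, without involving the lactone or the stereocentres.

Step 15
Reactants: 30 (4S,5R,10R)-12-methoxy-11,14-dioxoabieta-6,8,12-trien-19,20-olide
Product: 31 (4S,5R,10R)-12-hydroxy-11,14-dioxoabieta-6,8,12-trien-19,20-olide
Conditions: BCl3, CH2Cl2, −78 → 0 °C; H2O
Reagents that add atoms: none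
Why: Lewis acid ether cleavage, in which boron chelated between the C11 carbonyl and the C12 methoxy oxygen activates the vinylogous methyl ester for O–CH3 cleavage without base, so the lactone and the vinyl quinone should stay intact.

Step 16
Reactants: 31 (4S,5R,10R)-12-hydroxy-11,14-dioxoabieta-6,8,12-trien-19,20-olide
Product: 32 (4S,5R,10R)-12-acetoxy-11,14-dioxoabieta-6,8,12-trien-19,20-olide
Conditions: Ac2O, pyridine, DMAP (cat.), CH2Cl2, 0 → 25 °C
Reagents that add atoms: acetic anhydride CC(=O)OC(C)=O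
Why: O-Acylation of the acidic hydroxyquinone gives the enol acetate of the target.

**Compound list**

1 | 1,2,4-trimethoxybenzene | COc1ccc(OC)c(OC)c1 | starting material
2 | (2,3,6-trimethoxyphenyl)lithium | [Li]c1c(OC)ccc(OC)c1OC | intermediate
3 | 2-(2,3,6-trimethoxyphenyl)propan-2-ol | CC(C)(O)c1c(OC)ccc(OC)c1OC | intermediate
4 | 2-isopropyl-1,3,4-trimethoxybenzene | CC(C)c1c(OC)ccc(OC)c1OC | intermediate
5 | 3-isopropyl-2,4,5-trimethoxybenzaldehyde | COc1cc(C=O)c(OC)c(C(C)C)c1OC | intermediate
6 | lithium α-amino alkoxide of 5 (adduct of the aldehyde with lithium [2-(dimethylamino)ethyl](methyl)amide) | COc1cc(C(O[Li])N(C)CCN(C)C)c(OC)c(C(C)C)c1OC | intermediate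
7 | 6-lithio derivative of 6 | COc1c([Li])c(C(O[Li])N(C)CCN(C)C)c(OC)c(C(C)C)c1OC | intermediate
8 | lithium 2-arylethoxide from 7 and ethylene oxide (amino alkoxide retained) | COc1c(CCO[Li])c(C(O[Li])N(C)CCN(C)C)c(OC)c(C(C)C)c1OC | intermediate
9 | tert-butyldimethylsilyl ether of 8 (amino alkoxide retained) | COc1c(CCO[Si](C)(C)C(C)(C)C)c(C(O[Li])N(C)CCN(C)C)c(OC)c(C(C)C)c1OC | intermediate
10 | 6-[2-(tert-butyldimethylsilyloxy)ethyl]-3-isopropyl-2,4,5-trimethoxybenzaldehyde | COc1c(CCO[Si](C)(C)C(C)(C)C)c(C=O)c(OC)c(C(C)C)c1OC | intermediate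
11 | 4,4-diethoxybut-1-yne | C#CCC(OCC)OCC | starting material
12 | dicyclohexyl[(1E)-4,4-diethoxybut-1-en-1-yl]borane | CCOC(OCC)C/C=C/B(C1CCCCC1)C1CCCCC1 | intermediate
13 | [(1E)-4,4-diethoxybut-1-en-1-yl](ethyl)zinc | CCOC(OCC)C/C=C/[Zn]CC | intermediate
14 | (1S,2E)-1-{6-[2-(tert-butyldimethylsilyloxy)ethyl]-3-isopropyl-2,4,5-trimethoxyphenyl}-5,5-diethoxypent-2-en-1-ol | COc1c(CCO[Si](C)(C)C(C)(C)C)c([C@@H](O)/C=C/CC(OCC)OCC)c(OC)c(C(C)C)c1OC | intermediate
15 | (1S,2E)-5,5-diethoxy-1-[6-(2-hydroxyethyl)-3-isopropyl-2,4,5-trimethoxyphenyl]pent-2-en-1-ol | COc1c(CCO)c([C@@H](O)/C=C/CC(OCC)OCC)c(OC)c(C(C)C)c1OC | intermediate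
16 | (1S)-1-[(1E)-4,4-diethoxybut-1-en-1-yl]-7-isopropyl-5,6,8-trimethoxyisochroman-3-ol (both anomers) | OC1Cc2c(OC)c(OC)c(C(C)C)c(OC)c2[C@H](/C=C/CC(OCC)OCC)O1 | intermediate
17 | (1S)-1-[(1E)-4,4-diethoxybut-1-en-1-yl]-7-isopropyl-5,6,8-trimethoxyisochroman-3-one | O=C1Cc2c(OC)c(OC)c(C(C)C)c(OC)c2[C@H](/C=C/CC(OCC)OCC)O1 | intermediate
18 | lithium enolate of 17 | [Li]OC1=Cc2c(OC)c(OC)c(C(C)C)c(OC)c2[C@H](/C=C/CC(OCC)OCC)O1 | intermediate
19 | (1S)-4-(3-chloropropyl)-1-[(1E)-4,4-diethoxybut-1-en-1-yl]-7-isopropyl-5,6,8-trimethoxyisochroman-3-one (both C4 epimers of the isochromanone) | O=C1C(CCCCl)c2c(OC)c(OC)c(C(C)C)c(OC)c2[C@H](/C=C/CC(OCC)OCC)O1 | intermediate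
20 | (1S)-4-(3-chloropropyl)-1-[(1E)-4,4-diethoxybut-1-en-1-yl]-7-isopropyl-5,6,8-trimethoxy-3-(trimethylsilyloxy)-1H-isochromene | C[Si](C)(C)OC1=C(CCCCl)c2c(OC)c(OC)c(C(C)C)c(OC)c2[C@H](/C=C/CC(OCC)OCC)O1 | intermediate
21 | trimethylsilyl (1R,2R)-1-(3-chloropropyl)-2-(2,2-diethoxyethyl)-6-isopropyl-5,7,8-trimethoxy-1,2-dihydronaphthalene-1-carboxylate | COc1c(OC)c(C(C)C)c(OC)c2c1[C@@](C(=O)O[Si](C)(C)C)(CCCCl)[C@H](CC(OCC)OCC)C=C2 | intermediate
22 | (1R,2R)-1-(3-chloropropyl)-2-(2,2-diethoxyethyl)-6-isopropyl-5,7,8-trimethoxy-1,2-dihydronaphthalene-1-carboxylic acid | COc1c(OC)c(C(C)C)c(OC)c2c1[C@@](C(=O)O)(CCCCl)[C@H](CC(OCC)OCC)C=C2 | intermediate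
23 | methyl (1R,2R)-1-(3-chloropropyl)-2-(2,2-diethoxyethyl)-6-isopropyl-5,7,8-trimethoxy-1,2-dihydronaphthalene-1-carboxylate | COc1c(OC)c(C(C)C)c(OC)c2c1[C@@](C(=O)OC)(CCCCl)[C@H](CC(OCC)OCC)C=C2 | intermediate
24 | [(1R,2R)-1-(3-chloropropyl)-2-(2,2-diethoxyethyl)-6-isopropyl-5,7,8-trimethoxy-1,2-dihydronaphthalen-1-yl]methanol | COc1c(OC)c(C(C)C)c(OC)c2c1[C@@](CO)(CCCCl)[C@H](CC(OCC)OCC)C=C2 | intermediate
25 | (4aR,10bR)-10b-(3-chloropropyl)-8-isopropyl-7,9,10-trimethoxy-3,4,4a,10b-tetrahydro-1H-benzo[h]isochromen-3-ol (both anomers) | COc1c(OC)c(C(C)C)c(OC)c2c1[C@]3(CCCCl)COC(O)C[C@@H]3C=C2 | intermediate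
26 | (4aR,10bR)-10b-(3-chloropropyl)-8-isopropyl-7,9,10-trimethoxy-1,4,4a,10b-tetrahydro-3H-benzo[h]isochromen-3-one | COc1c(OC)c(C(C)C)c(OC)c2c1[C@]3(CCCCl)COC(=O)C[C@@H]3C=C2 | intermediate
27 | lithium enolate of 26 | COc1c(OC)c(C(C)C)c(OC)c2c1[C@]3(CCCCl)COC(O[Li])=C[C@@H]3C=C2 | intermediate
28 | (4aS,10bR)-10b-(3-chloropropyl)-8-isopropyl-7,9,10-trimethoxy-4-methyl-1,4,4a,10b-tetrahydro-3H-benzo[h]isochromen-3-one (both C4 epimers) | COc1c(OC)c(C(C)C)c(OC)c2c1[C@]3(CCCCl)COC(=O)C(C)[C@@H]3C=C2 | intermediate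
29 | (4S,5R,10R)-11,12,14-trimethoxyabieta-6,8,11,13-tetraen-19,20-olide | COc1c(OC)c(C(C)C)c(OC)c2c1[C@]13CCC[C@](C)(C(=O)OC1)[C@@H]3C=C2 | intermediate
30 | (4S,5R,10R)-12-methoxy-11,14-dioxoabieta-6,8,12-trien-19,20-olide | COC1=C(C(C)C)C(=O)C2=C(C1=O)[C@]13CCC[C@](C)(C(=O)OC1)[C@@H]3C=C2 | intermediate
31 | (4S,5R,10R)-12-hydroxy-11,14-dioxoabieta-6,8,12-trien-19,20-olide | OC1=C(C(C)C)C(=O)C2=C(C1=O)[C@]13CCC[C@](C)(C(=O)OC1)[C@@H]3C=C2 | intermediate
32 | (4S,5R,10R)-12-acetoxy-11,14-dioxoabieta-6,8,12-trien-19,20-olide | CC(=O)OC1=C(C(C)C)C(=O)C2=C(C1=O)[C@]13CCC[C@](C)(C(=O)OC1)[C@@H]3C=C2 | target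

**Step count**

Total step count: 16. Longest linear sequence: 16 steps (1 to 32); 11 enters in step 5.

**Steps most likely to fail**

First risk, step 9. The C7–O bond of the silyl ketene acetal is benzylic, allylic and activated by ortho and para methoxy groups, so it may ionise before or instead of the concerted shift, and the transfer of chirality from C7 would then be lost. Enolisation or O-silylation at the crowded C10 may also stay incomplete. The fallback for step 9 sets out from 19 and comes back to the route at 24; it avoids the enolate and uses a neutral cyclic enol ether at the aldehyde oxidation level. Reduction of 19 with iBu2AlH (CH2Cl2, −78 °C) should give the lactol (1S)-4-(3-chloropropyl)-1-[(1E)-4,4-diethoxybut-1-en-1-yl]-7-isopropyl-5,6,8-trimethoxyisochroman-3-ol F1 as a mixture of isomers. Treatment with MeSO2Cl and Et3N (CH2Cl2, 0 °C) should give in the flask the anomeric sulfonate (1S)-4-(3-chloropropyl)-1-[(1E)-4,4-diethoxybut-1-en-1-yl]-7-isopropyl-5,6,8-trimethoxyisochroman-3-yl methanesulfonate F2 which is not isolated. On warming to 40 °C it should lose methanesulfonic acid and give the cyclic allyl vinyl ether (1S)-4-(3-chloropropyl)-1-[(1E)-4,4-diethoxybut-1-en-1-yl]-7-isopropyl-5,6,8-trimethoxy-1H-isochromene F3 in the same pot. Heating (toluene, 110 °C) should bring about the thermal Claisen rearrangement through the same boat and give (1R,2R)-1-(3-chloropropyl)-2-(2,2-diethoxyethyl)-6-isopropyl-5,7,8-trimethoxy-1,2-dihydronaphthalene-1-carbaldehyde F4 with the configuration of the main route. NaBH4 (MeOH, 0 °C) then gives 24, from which acetal hydrolysis and lactol closure follow as planned.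

Second risk, step 5. Addition to the 2,6-disubstituted aldehyde may be slow, and the facial selectivity may be poor or even reversed relative to the benzaldehyde model. The fallback for step 5 sets out from 10 and comes back to the route at 14; it resolves instead of inducing. The alkenylzinc 13 is added to 10 with achiral 2-(dimethylamino)ethanol as promoter (toluene, 0 °C) to give racemic (2E)-1-{6-[2-(tert-butyldimethylsilyloxy)ethyl]-3-isopropyl-2,4,5-trimethoxyphenyl}-5,5-diethoxypent-2-en-1-ol F5 without facial control. Sharpless kinetic resolution (Ti(OiPr)4, L-(+)-diisopropyl tartrate, t-BuOOH, 4 Å molecular sieves, CH2Cl2, −20 °C) should consume the (1R) enantiomer as the anti epoxy alcohol (S)-{6-[2-(tert-butyldimethylsilyloxy)ethyl]-3-isopropyl-2,4,5-trimethoxyphenyl}[(2S,3S)-3-(2,2-diethoxyethyl)oxiran-2-yl]methanol F6 and leave the (1S) enantiomer, which is 14.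

Third risk, step 14. The one-electron oxidant (tetravalent cerium) may attack the electron-rich styrene-type C6=C7 bond or the allylic C5–H. Oxidation may also run across C11/C12 to the ortho-quinone instead of across C11/C14. The fallback for step 14 sets out from 29 and comes back to the route at 31; it reaches the hydroxyquinone without a cerium reagent and without a separate cleavage of the vinylogous ester. Exhaustive ether cleavage (BBr3, CH2Cl2, −78 → 0 °C; aqueous work-up under argon) should give (4S,5R,10R)-11,12,14-trihydroxyabieta-6,8,11,13-tetraen-19,20-olide F7 with the lactone intact, because its alkyl C20–O bond is neopentyl and should resist bromide. Stirring its solution in EtOAc under O2 (25 °C) should oxidise this hydroxyhydroquinone to 31, as is general for 1,2,4-trihydroxybenzenes.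

Further compounds
F1 | step 9 | (1S)-4-(3-chloropropyl)-1-[(1E)-4,4-diethoxybut-1-en-1-yl]-7-isopropyl-5,6,8-trimethoxyisochroman-3-ol | OC1C(CCCCl)c2c(OC)c(OC)c(C(C)C)c(OC)c2[C@H](/C=C/CC(OCC)OCC)O1
F2 | step 9 | (1S)-4-(3-chloropropyl)-1-[(1E)-4,4-diethoxybut-1-en-1-yl]-7-isopropyl-5,6,8-trimethoxyisochroman-3-yl methanesulfonate | CS(=O)(=O)OC1C(CCCCl)c2c(OC)c(OC)c(C(C)C)c(OC)c2[C@H](/C=C/CC(OCC)OCC)O1
F3 | step 9 | (1S)-4-(3-chloropropyl)-1-[(1E)-4,4-diethoxybut-1-en-1-yl]-7-isopropyl-5,6,8-trimethoxy-1H-isochromene | C1=C(CCCCl)c2c(OC)c(OC)c(C(C)C)c(OC)c2[C@H](/C=C/CC(OCC)OCC)O1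
F4 | step 9 | (1R,2R)-1-(3-chloropropyl)-2-(2,2-diethoxyethyl)-6-isopropyl-5,7,8-trimethoxy-1,2-dihydronaphthalene-1-carbaldehyde | COc1c(OC)c(C(C)C)c(OC)c2c1[C@@](C=O)(CCCCl)[C@H](CC(OCC)OCC)C=C2
F5 | step 5 | racemic (2E)-1-{6-[2-(tert-butyldimethylsilyloxy)ethyl]-3-isopropyl-2,4,5-trimethoxyphenyl}-5,5-diethoxypent-2-en-1-ol | COc1c(CCO[Si](C)(C)C(C)(C)C)c(C(O)/C=C/CC(OCC)OCC)c(OC)c(C(C)C)c1OC
F6 | step 5 | (S)-{6-[2-(tert-butyldimethylsilyloxy)ethyl]-3-isopropyl-2,4,5-trimethoxyphenyl}[(2S,3S)-3-(2,2-diethoxyethyl)oxiran-2-yl]methanol | COc1c(CCO[Si](C)(C)C(C)(C)C)c([C@H](O)[C@@H]2O[C@H]2CC(OCC)OCC)c(OC)c(C(C)C)c1OC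
F7 | step 14 | (4S,5R,10R)-11,12,14-trihydroxyabieta-6,8,11,13-tetraen-19,20-olide | Oc1c(O)c(C(C)C)c(O)c2c1[C@]13CCC[C@](C)(C(=O)OC1)[C@@H]3C=C2
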